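## Structural features

The target 34 is a 1,16-cyclo-clerodane. Cyclohexene ring A (C1–C5, C10; C3=C4), cyclohexane ring B (C5–C10) and cycloheptanone ring C (C1, C10, C9, C11, C12, C13, C16) all meet at the carbinol carbon C10. Ring C is fused to a furan through C13=C16, and an α,β-unsaturated γ-lactone (C4–C18–O–C19–C5) bridges the A/B junction. Six stereocentres are contiguous (C7–C8–C9–C10–C5 and C10–C1; 1R,5S,7R,8S,9S,10S). C5 and C9 are quaternary and flank the tertiary alcohol C10. On ring B the C19 arm, the C7 oxygen and C20 lie on one face (all axial in the trans-decalin chair), and 10-OH lies on the other. The fragile parts are the furan (acid, oxidants, electrophiles), the tertiary C10 alcohol once a carbonyl sits on C5 (retro-aldol), the secondary acetate and the enoate lactone. The real difficulty is the congested C9–C10–C5 triad, together with the fact that C1 must be bonded both to the furan α-carbon C16 and into ring A. The key step exploits the fact that C1 is the α-carbon of a C10 carbonyl while C16 is the nucleophilic α-position of a 3-substituted furan held five atoms away (C13–C12–C11–C9–C10). An oxidised C10 enol ether, electrophilic at C1, can therefore be captured by C16 to close ring C before any stereocentre at C1, C5 or C10 exists. The C10 ketone released by this closure is then used twice: it keeps C1 acidic for attaching C2/C3, and it is the acceptor for the C5–C10 bond of ring B.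

## Logic of the disconnections

34 ⇒ 33. The C7 O–acetyl bond is cut last, because an acetate would not survive the organometallic, fluoride and basic steps. The forward step must acylate the hindered secondary C7–OH and leave the tertiary C10–OH alone.

33 ⇒ 31. The lactone C–O bond (O19–C18), both silyl ethers and the C12 ketal are cut together. The lactone then becomes a carboxylic acid at C18 and a protected C19 alcohol, and the C12 ketone stays masked to the end. The forward step must lactonise only through O19; O10 is anti to C18 across C4–C5 and cannot reach it.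

31 ⇒ 29. C18 is taken back from the acid to the inner carbon of a vinyl group on C4. This costs one sacrificial carbon but makes ring A the product of a metathesis. The forward cleavage must select the terminal alkene over the ring alkene and the furan.

29 ⇒ 28. Ring A is opened at C3=C4. The diene becomes an enyne with an allyl group on C1 and an ethynyl group on C5, so ring A and the C3=C4 position arise in one catalytic, redox-neutral step. The demand is a 1,7-enyne whose two arms are gauche across C1–C10.

28 ⇒ 27. The C4≡C18 triple bond is cut to a C4 aldehyde (one-carbon homologation). The forward step must work on a neopentyl aldehyde without reversing the aldol that made it.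

27 ⇒ 26. The C5–C10 bond of ring B is cut (aldol transform), which removes two stereocentres (C5, C10) and a ring. The forward step must enolise the aldehyde at C5 while the acidic C1–H next to the C10 ketone does no harm, and must attack the face of C10 that gives 10-OH anti to C20.

26 ⇒ 22 + 23. The C1–C2 bond is cut and C4 is returned to a silyl-protected CH2OH. C1 is alkylated while it is still the α-carbon of the C10 ketone (most acidic site), because after the aldol it is only furfurylic. For the same reason C4 is carried as an alcohol and not as an ester: an ester cannot be reduced or vinylated selectively beside the C10 ketone, and it would not survive the methyl addition that makes C1.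

22 ⇒ 21. The C1–C16 bond of ring C is cut (the key disconnection), leaving a C10 silyl enol ether and a free furan α-position. One ring and no stereocentre are lost. An atom-by-atom comparison of 21 and 22 with 34 confirms that C7 (R), C8 (S) and C9 (S) already have the configuration of the target. The only competing furan site that a seven-membered closure could reach is the β-carbon C14, not C15. The forward step must oxidise the enol ether without destroying the furan, the ketal or the silyl ethers.

21 ⇒ 18. The C10–C1 bond and the two O–Si bonds are cut, so the methyl ketone and the C7 oxygen are masked together as a γ-lactone. This keeps C10 inert while C12 is built and ketalised, and a free 1,4-diketone (C10/C12), which would cyclodehydrate to a furan under acid, is never formed. The forward steps need a single methyl addition to the lactone and trapping of the open keto alkoxide.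

18 ⇒ 15 + 16. The C12–C13 bond and the dioxolane are cut, giving a Weinreb amide on C11 and a 3-furyl nucleophile. The demand is addition to the amide in preference to the hindered lactone carbonyl.

15 ⇒ 12 + 14. The C9–C11 and C9–C20 bonds are cut. Two successive alkylations of the lactone enolate build the quaternary C9 under control of the adjacent C8 methyl group. The order (methyl first, then the C11 arm) is dictated by the second electrophile entering anti to C17.

12 ⇒ 8 + 9. The C7–C8 bond is cut (crotylation transform) and C10 is returned to a terminal alkene carbon. C7 and C8 then come from one reagent-controlled step on an aldehyde without α-stereocentre. The demand is anti selectivity and the (R) carbinol.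

8 ⇒ 1 + 2. The C5–C19 bond is cut (hydroxymethylation of an acyl oxazolidinone). C5 is erased later in the aldol step, so it is set only to keep every intermediate a single isomer; the demand is differentiation of the two CH2O arms (C19 as TBDPS ether, C4 as TBS ether).

## Other disconnections considered

Alternative 1: The cut is C4–C5, with the lactone C–O bond already present as an ester of O19.
- Forward step: the (Z)-2-iodobut-2-enoate A2 (rings B and C and the C10 carbinol in place, C5=C6 alkene) would add zerovalent palladium, undergo 5-exo-trig carbopalladation at C5 and lose a β-hydrogen from C7. This would give the (E)-ethylidene lactone A1 with a C6=C7 silyl enol ether.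
- In its favour: an intramolecular Heck reaction is a dependable way to a quaternary carbon, and the lactone is closed in the same step. The resulting C7 ketone could be reduced from the equatorial side to the axial C7 alcohol. On these two points (C5 and C7) it would be better than the chosen plan, which relies on an aldol for C5.
- Against it: ring A stays open in A1. C1 (furfuryl CH2) and C2 (methyl of the ethylidene) are both unactivated sp3 carbons, and joining them needs a γ-deprotonated alkylidene lactone plus an electrophilic, oxidised C1. The face of C5 attacked is not obviously biased. A2 itself already needs ring C and the C9/C10 pair, so the anodic closure or an equivalent would still be required.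
- Comparison: structurally it fixes the lactone early and ring A late; mechanistically it is two-electron organopalladium chemistry against electron-transfer chemistry. In step count it is probably equal up to A1 and longer after it.

Alternative 2: The cuts are C5–C10 and C3–C4.
- Forward step: in A4 a 2-alkylfuran, whose substituted α-carbon is C10, would add as the diene to the tethered butenolide alkene C4=C5 and give the oxygen-bridged adduct A3.
- In its favour: two rings, two C–C bonds, the quaternary C5 and the C10 oxygen would arise in one thermal step. The short tether should force the C5/C10 relationship (C19 anti to O10), which is better than the chosen plan, where this relationship depends on a transition-state preference. Base-induced opening of the bridge would give C3=C4 and 10-OH directly.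
- Against it: furan cycloadditions with a β,β-disubstituted butenolide are slow and reversible. The π-face relative to C9 is controlled only by C7–C9 in a flexible tether. The furan consumed is not the furan of the target, so ring C, the C12 ketone and the C13–C16 furan would all have to be built afterwards on a hindered C1=C2 alkene next to two quaternary carbons.
- Comparison: structurally it starts from the opposite end (rings A/B first, ring C last); mechanistically it is pericyclic and needs no oxidant, which is an advantage for the acid- and oxidant-sensitive groups. In step economy the key step is more productive than the chosen one, but the endgame would be clearly longer.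

Alternative 3: The cuts are C4–C5 and C1–C10.
- Forward step: the C5 enolate of the ring B ketone A6 would add to C4 of the ynone ester A7. The C1 enolate formed after proton transfer (α to the C2 ketone and furfurylic) would then add to the C10 ketone and give the ketol A5.
- In its favour: it is convergent and brings ring A, C18 at the right oxidation level, the C3=C4 alkene and three stereocentres in one operation. It uses the same acidity at C1 that the chosen plan uses in compound 22. In convergence it is the better plan.
- Against it: a fully substituted enolate must add to an alkynone with the right regiochemistry and with the alkene geometry that lets C1 reach C10. The aldol onto the hindered C10 ketone has the same reversibility problem as step 20 (equal on this point). The C2 carbonyl is surplus and would have to be removed beside an enoate, a furan and a bromide. Ring C would still have to be closed from C13–Br to C12.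
- Comparison: structurally ring C is made last by polar chemistry instead of first by electron transfer; mechanistically it is all enolate chemistry. In step count it could equal or beat the chosen plan only if removal of the C2 oxygen were short.

Key step: step 16

Remark: clerodane atom numbers are used for every intermediate (TBS = tert-butyldimethylsilyl, TBDPS = tert-butyldiphenylsilyl). Compounds 24–26 are assumed to be C1-epimer mixtures that equilibrate under the conditions of step 20, and C5 of 4–26 is an arbitrary but defined centre that is erased in step 20.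

Step 1
Reactants: 1 (R)-4-benzyl-1,3-oxazolidin-2-one; 2 pent-4-enoyl chloride
Product: 3 (R)-4-benzyl-3-(pent-4-enoyl)-1,3-oxazolidin-2-one
Conditions: n-BuLi, THF, −78 °C; then 2, −78 → 0 °C
Reagents that add atoms: none
Why: N-acylation of the lithiated Evans auxiliary; no stereocentre is formed, and the auxiliary is attached to control C5 in step 2.

Step 2
Reactants: 3 (R)-4-benzyl-3-(pent-4-enoyl)-1,3-oxazolidin-2-one
Product: 4 (R)-4-benzyl-3-[(2S)-2-(hydroxymethyl)pent-4-enoyl]-1,3-oxazolidin-2-one
Conditions: TiCl4, i-Pr2NEt, CH2Cl2, 0 °C; then 1,3,5-trioxane, TiCl4, 0 °C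
Reagents that add atoms: 1,3,5-trioxane, C1OCOCO1
Why: Evans hydroxymethylation (titanium enolate aldol with a formaldehyde equivalent) introduces C19 with its oxygen; the chelated Z-enolate should be attacked on the face away from the benzyl group, which sets C5 as (S) in 4.

Step 3
Reactants: 4 (R)-4-benzyl-3-[(2S)-2-(hydroxymethyl)pent-4-enoyl]-1,3-oxazolidin-2-one
Product: 5 (R)-4-benzyl-3-[(2S)-2-(TBDPS-oxymethyl)pent-4-enoyl]-1,3-oxazolidin-2-one
Conditions: TBDPSCl, imidazole, DMF, 0 °C → rt
Reagents that add atoms: tert-butyl(chloro)diphenylsilane, CC(C)(C)[Si](Cl)(c1ccccc1)c1ccccc1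
Why: Silylation of the primary C19 alcohol; the TBDPS group is chosen because it resists 1,3-migration in step 4 and survives until step 25.

Step 4
Reactants: 5 (R)-4-benzyl-3-[(2S)-2-(TBDPS-oxymethyl)pent-4-enoyl]-1,3-oxazolidin-2-one
Product: 6 (2R)-2-(TBDPS-oxymethyl)pent-4-en-1-ol
Conditions: LiBH4, MeOH (1 equiv), Et2O, 0 °C
Reagents that add atoms: none
Why: Reductive removal of the auxiliary from the N-acyl oxazolidinone gives the C4 primary alcohol; C5 is not touched and the auxiliary 1 should be recovered.

Step 5
Reactants: 6 (2R)-2-(TBDPS-oxymethyl)pent-4-en-1-ol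
Product: 7 (2R)-1-(TBS-oxy)-2-(TBDPS-oxymethyl)pent-4-ene
Conditions: TBSCl, imidazole, CH2Cl2, rt
Reagents that add atoms: tert-butyl(chloro)dimethylsilane, CC(C)(C)[Si](C)(C)Cl
Why: Silylation of the C4 alcohol with a group that can later be removed (primary TBS) in the presence of the secondary TBS ether and the TBDPS ether.

Step 6
Reactants: 7 (2R)-1-(TBS-oxy)-2-(TBDPS-oxymethyl)pent-4-ene
Product: 8 (3R)-4-(TBS-oxy)-3-(TBDPS-oxymethyl)butanal (C7 aldehyde)
Conditions: O3, CH2Cl2/MeOH, −78 °C; then PPh3, −78 °C → rt
Reagents that add atoms: ozone, [O-][O+]=O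
Why: Ozonolysis with reductive work-up cleaves the only alkene to the C7 aldehyde; the stereocentre is β to the carbonyl and is not at risk.

Step 7
Reactants: 8 (3R)-4-(TBS-oxy)-3-(TBDPS-oxymethyl)butanal; 9 (E)-but-2-ene
Product: 10 (3S,4R,6R)-7-(TBS-oxy)-6-(TBDPS-oxymethyl)-3-methylhept-1-en-4-ol (anti; C7 R; C8 S)
Conditions: 9, KOt-Bu, n-BuLi, THF, −78 → −45 °C; (−)-Ipc2BOMe, −78 °C; BF3·OEt2; then 8, −78 °C; NaOH, H2O2, 0 °C → rt
Reagents that add atoms: none
Why: Brown (E)-crotylboration; the chair transition state of the (E)-crotylborane gives the anti relationship, and the isopinocampheyl groups of the (−)-Ipc2BOMe series should deliver the (R) carbinol at C7 and (S) at C8 under reagent control.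

Step 8
Reactants: 10 (3S,4R,6R)-7-(TBS-oxy)-6-(TBDPS-oxymethyl)-3-methylhept-1-en-4-ol
Product: 11 (3S,4R,6R)-7-(TBS-oxy)-6-(TBDPS-oxymethyl)-3-methylheptane-1,4-diol
Conditions: 9-BBN, THF, 0 °C → rt; then NaOH, H2O2, 0 °C
Reagents that add atoms: hydrogen peroxide, OO
Why: Anti-Markovnikov hydroboration–oxidation of the terminal alkene puts the oxygen on C10; no stereocentre is formed.

Step 9
Reactants: 11 (3S,4R,6R)-7-(TBS-oxy)-6-(TBDPS-oxymethyl)-3-methylheptane-1,4-diol
Product: 12 (4S,5R)-5-[(2R)-3-(TBS-oxy)-2-(TBDPS-oxymethyl)propyl]-4-methyldihydrofuran-2(3H)-one (trans lactone; C10 carbonyl)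
Conditions: TEMPO (cat.), PhI(OAc)2, CH2Cl2, rt
Reagents that add atoms: none
Why: Oxoammonium oxidation selects the primary alcohol; the aldehyde closes to the lactol with O7 and is oxidised on to the γ-lactone, which masks C10 and O7 together.

Step 10
Reactants: 12 (4S,5R)-5-[(2R)-3-(TBS-oxy)-2-(TBDPS-oxymethyl)propyl]-4-methyldihydrofuran-2(3H)-one
Product: 13 (3S,4S,5R)-3,4-dimethyl lactone (C20 on C9; 3,4-trans)
Conditions: LiN(i-Pr)2, THF, −78 °C; then MeI, −78 → −40 °C
Reagents that add atoms: iodomethane, CI
Why: Alkylation of the lactone enolate introduces C20; the configuration formed at C9 is irrelevant because C9 is enolised again in step 11.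

Step 11
Reactants: 13 (3S,4S,5R)-3,4-dimethyl lactone; 14 2-bromo-N-methoxy-N-methylacetamide
Product: 15 2-[(3S,4S,5R)-3,4-dimethyl-2-oxo-5-substituted tetrahydrofuran-3-yl]-N-methoxy-N-methylacetamide (C9 quaternary; C11 arm trans to C17)
Conditions: LiN(i-Pr)2, THF, −78 °C; then 14, DMPU, −78 → −20 °C
Reagents that add atoms: none
Why: Alkylation of the trisubstituted lactone enolate with an activated α-halo amide; the electrophile should enter anti to the methyl group on the neighbouring C8, so that C20 ends cis to C17 and C9 is (S).

Step 12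
Reactants: 15 Weinreb amide lactone; 16 3-bromofuran
Product: 17 (3S,4S,5R)-3-[2-(furan-3-yl)-2-oxoethyl]-3,4-dimethyl lactone (C12 ketone)
Conditions: 16, n-BuLi, THF, −78 °C; then 15, −78 °C; AcOH
Reagents that add atoms: none
Why: Bromine–lithium exchange gives 3-furyllithium, which should add to the unhindered Weinreb amide to form a stable chelated adduct (ketone after work-up), while the lactone carbonyl is shielded by the quaternary C9.

Step 13
Reactants: 17 furyl ketone lactone
Product: 18 (3S,4S,5R)-3-{[2-(furan-3-yl)-1,3-dioxolan-2-yl]methyl}-3,4-dimethyl lactone (C12 dioxolane)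
Conditions: TMSOCH2CH2OTMS, TMSOTf (cat.), CH2Cl2, −78 → −20 °C; pyridine
Reagents that add atoms: 1,2-bis(trimethylsilyloxy)ethane, C[Si](C)(C)OCCO[Si](C)(C)C
Why: Noyori ketalisation converts the aryl ketone to the dioxolane under aprotic conditions that spare both silyl ethers and the lactone; C10 is still a lactone carbonyl, so no 1,4-diketone is exposed to acid.

Step 14
Reactants: 18 dioxolane lactone
Product: 19 (5R,7R,8S,9S)-7-hydroxy C10 methyl ketone (in equilibrium with its five-membered lactol)
Conditions: MeLi, Et2O/THF, −78 °C; AcOH at −78 °C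
Reagents that add atoms: methyllithium, [Li]C
Why: Single addition of methyllithium to the lactone introduces C1; the tetrahedral lithium lactolate next to the quaternary C9 is stable at −78 °C, so a second addition should not occur.

Step 15
Reactants: 19 hydroxy methyl ketone (lactol)
Product: 21 (5R,7R,8S,9S)-C10 TBS enol ether with 7-OTBS; 4-OTBS; 19-OTBDPS; 12-dioxolane (key-step substrate), via dipotassium C7-alkoxide C10-enolate 20 (not isolated)
Conditions: KN(SiMe3)2 (2.5 equiv), THF, −78 → 0 °C; then TBSCl, −78 °C → rt
Reagents that add atoms: tert-butyl(chloro)dimethylsilane, CC(C)(C)[Si](C)(C)Cl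
Why: The lactolate opens reversibly to the keto alkoxide, whose methyl group is deprotonated irreversibly by the second equivalent of base; O-silylation of both oxygens then gives the only possible enol ether (C9 is quaternary) without a Lewis acid that could open the dioxolane.

Step 16
Reactants: 21 C10 TBS enol ether (key-step substrate)
Product: 22 (5R,7R,8S,9S)-furan-fused cycloheptanone (ring C closed; C10 ketone; C12 dioxolane) carrying the C9 arm with 7-OTBS; 4-OTBS; 19-OTBDPS
Conditions: reticulated vitreous carbon anode, Pt cathode, undivided cell, constant current (about 2.1 F/mol), LiClO4 (0.1 M), 2,6-lutidine, MeOH/CH2Cl2 (1:4), rt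
Reagents that add atoms: none
Why: Anodic oxidative cyclisation. One-electron oxidation at the carbon anode turns the electron-rich C1=C10 silyl enol ether into a radical cation that is electrophilic at C1; if the furan were oxidised instead, its radical cation would be trapped by the enol ether at the same two atoms, so both paths converge. The furan adds through C16, the α-carbon next to the tether, in a 7-endo-trig closure (ring atoms C1, C10, C9, C11, C12, C13, C16) that keeps C13=C16 inside ring C; a second electron transfer, loss of the C16 proton and transfer of the silyl group to methanol restore the furan and release the C10 ketone. The closest known reaction type is the anodic coupling of silyl enol ethers with tethered 3-alkylfurans to furan-annulated six- and seven-membered ketones. No stereocentre is created, and C7–C9 are spectators (C9 is quaternary, C7 and C8 are not acidic). Site selectivity rests on the furan: C15 cannot be reached, and the β-carbon C14, which could also give a seven-membered ring, is far less nucleophilic than C16, where the developing cation is stabilised by the ring oxygen. Chemoselectivity should be secured by the C12 dioxolane (a ketone would deactivate the furan), by the gem-disubstituted C9 (cyclisation outruns capture by methanol), by 2,6-lutidine (buffers the acid formed at the anode so that enol ether, ketal and silyl ethers survive) and by stopping the electrolysis near 2.1 F/mol (the 2,3-dialkylfuran product is itself oxidisable).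

Step 17
Reactants: 22 furan-fused cycloheptanone; 23 allyl bromide
Product: 24 C1-allyl derivative of 22 (C2 and C3 attached; C1 epimer mixture)
Conditions: LiN(SiMe3)2, THF, −78 °C; then 23, DMPU, −78 → −30 °C
Reagents that add atoms: none
Why: C-alkylation of the only possible enolate of the C10 ketone (C9 is quaternary; C1 is also furfurylic and therefore acidic); C1 remains epimerisable and is fixed in step 20.

Step 18
Reactants: 24 C1-allyl ketone
Product: 25 C4 primary alcohol of 24
Conditions: HF·pyridine, pyridine, THF, 0 °C
Reagents that add atoms: none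
Why: Buffered fluoride cleaves the primary TBS ether much faster than the hindered secondary TBS ether and the TBDPS ether and does not touch the dioxolane.

Step 19
Reactants: 25 C4 alcohol
Product: 26 C4 aldehyde of 24
Conditions: Dess–Martin periodinane, NaHCO3, CH2Cl2, 0 °C → rt
Reagents that add atoms: none
Why: Buffered hypervalent-iodine oxidation of a primary alcohol; ketone, furan, alkene, ketal and silyl ethers are inert, and the base-sensitive β-silyloxy aldehyde is not exposed to amine.

Step 20
Reactants: 26 C4 aldehyde
Product: 27 (1R,5S,7R,8S,9S,10S)-1-allyl-5-formyl-10-hydroxy bicycle (ring B closed onto ring C) with 7-OTBS; 19-OTBDPS; 12-dioxolane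
Conditions: K2CO3, MeOH, 0 °C → rt (0.01 M)
Reagents that add atoms: none
Why: Intramolecular aldol addition (6-enolexo-exo-trig) of the C5 aldehyde enolate to the C10 ketone closes ring B; the C1 enolate has no six-membered pathway and only epimerises C1, so the isomer with the allyl group anti to the incoming C5 should be funnelled through. A chair transition state with the C9 arm pseudo-equatorial on ring C, C17 equatorial and the enolate oxygen gauche to O10 should give the trans B/C fusion with 10-OH anti to C20, C19 axial and the formyl group equatorial.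

Step 21
Reactants: 27 ring B aldol
Product: 28 5-ethynyl analogue of 27 (C4≡C18; 10-OH free)
Conditions: Me3SiCHN2, n-BuLi, THF, −78 °C; then 27, −78 → 0 °C
Reagents that add atoms: (trimethylsilyl)diazomethane, C[Si](C)(C)C=[N+]=[N-]
Why: Colvin homologation; the lithiated diazo compound adds to the aldehyde, loss of lithium trimethylsilanolate and N2 gives an alkylidene carbene, and 1,2-hydrogen shift gives the terminal alkyne. The lithium aldolate formed by the first equivalent is stable to retro-aldol at low temperature, which is why this reagent is preferred to a carbonate-mediated homologation.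

Step 22
Reactants: 28 enyne
Product: 29 (1R,5S,7R,8S,9S,10S)-tetracycle with ring A closed (C3=C4; vinyl group C18H=CH2 on C4)
Conditions: second-generation Grubbs catalyst (10 mol %), ethylene (1 atm), toluene, 60 °C
Reagents that add atoms: none
Why: Ring-closing enyne metathesis of the 1,7-enyne in the exo mode forms the C3=C4 bond of a six-membered ring and places the remaining two carbons as a vinyl group on C4; ethylene keeps the ruthenium methylidene active, and the allyl and ethynyl arms are gauche (both equatorial) across C1–C10.

Step 23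
Reactants: 29 diene
Product: 30 C18 enal (C3=C4–C18HO)
Conditions: OsO4 (cat.), NaIO4, 2,6-lutidine, dioxane/H2O (3:1), rt
Reagents that add atoms: osmium tetroxide, O=[Os](=O)(=O)=O; sodium periodate, [Na+].[O-]I(=O)(=O)=O
Why: Lemieux–Johnson cleavage; the monosubstituted terminal alkene should be osmylated before the trisubstituted ring alkene next to the quaternary C5 and before the furan, and periodate cleaves the diol to the conjugated aldehyde.

Step 24
Reactants: 30 enal
Product: 31 C18 carboxylic acid
Conditions: NaClO2, NaH2PO4, 2-methylbut-2-ene, t-BuOH/H2O, 0 °C → rt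
Reagents that add atoms: sodium chlorite, [Na+].[O-]Cl=O
Why: Pinnick oxidation of an α,β-unsaturated aldehyde; the alkene scavenger removes hypochlorous acid before it can attack the furan.

Step 25
Reactants: 31 C18 acid
Product: 33 7-deacetyl target (7,10-diol; C18–O19 lactone; C12 ketone), via desilylated dihydroxy acid ketal 32 (not isolated)
Conditions: n-Bu4NF, THF, 0 → 45 °C; then 2 M HCl (aq), rt
Reagents that add atoms: water, O
Why: Fluoride removes both silyl ethers; aqueous acid then hydrolyses the dioxolane to the C12 ketone and closes the γ-lactone between the C19 alcohol and the C18 acid. O10 is anti to C18 across C4–C5 and cannot compete.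

Step 26
Reactants: 33 7-deacetyl target
Product: 34 CNP0329797.2 (1R,5S,7R,8S,9S,10S)
Conditions: Ac2O, pyridine, DMAP (cat.), CH2Cl2, rt
Reagents that add atoms: acetic anhydride, CC(=O)OC(C)=O
Why: Acylation of the secondary C7 alcohol; the tertiary C10 alcohol between two quaternary carbons should not react under these conditions.

**Compound list**

1 | (R)-4-benzyl-1,3-oxazolidin-2-one | O=C1OC[C@@H](Cc2ccccc2)N1 | starting material
2 | pent-4-enoyl chloride | C=CCCC(Cl)=O | starting material
3 | (R)-4-benzyl-3-(pent-4-enoyl)-1,3-oxazolidin-2-one | C=CCCC(=O)N1[C@H](Cc2ccccc2)COC1=O | intermediate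
4 | (R)-4-benzyl-3-[(2S)-2-(hydroxymethyl)pent-4-enoyl]-1,3-oxazolidin-2-one | C=CC[C@@H](CO)C(=O)N1[C@H](Cc2ccccc2)COC1=O | intermediate
5 | (R)-4-benzyl-3-[(2S)-2-(TBDPS-oxymethyl)pent-4-enoyl]-1,3-oxazolidin-2-one | C=CC[C@@H](CO[Si](c1ccccc1)(c1ccccc1)C(C)(C)C)C(=O)N1[C@H](Cc2ccccc2)COC1=O | intermediate
6 | (2R)-2-(TBDPS-oxymethyl)pent-4-en-1-ol | C=CC[C@@H](CO[Si](c1ccccc1)(c1ccccc1)C(C)(C)C)CO | intermediate
7 | (2R)-1-(TBS-oxy)-2-(TBDPS-oxymethyl)pent-4-ene | C=CC[C@@H](CO[Si](c1ccccc1)(c1ccccc1)C(C)(C)C)CO[Si](C)(C)C(C)(C)C | intermediate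
8 | (3R)-4-(TBS-oxy)-3-(TBDPS-oxymethyl)butanal | O=CC[C@@H](CO[Si](c1ccccc1)(c1ccccc1)C(C)(C)C)CO[Si](C)(C)C(C)(C)C | intermediate
9 | (E)-but-2-ene | C/C=C/C | starting material
10 | (3S,4R,6R)-7-(TBS-oxy)-6-(TBDPS-oxymethyl)-3-methylhept-1-en-4-ol | C=C[C@H](C)[C@H](O)C[C@@H](CO[Si](c1ccccc1)(c1ccccc1)C(C)(C)C)CO[Si](C)(C)C(C)(C)C | intermediate
11 | (3S,4R,6R)-7-(TBS-oxy)-6-(TBDPS-oxymethyl)-3-methylheptane-1,4-diol | OCC[C@H](C)[C@H](O)C[C@@H](CO[Si](c1ccccc1)(c1ccccc1)C(C)(C)C)CO[Si](C)(C)C(C)(C)C | intermediate
12 | (4S,5R)-5-[(2R)-3-(TBS-oxy)-2-(TBDPS-oxymethyl)propyl]-4-methyldihydrofuran-2(3H)-one | O=C1C[C@H](C)[C@@H](C[C@@H](CO[Si](c2ccccc2)(c2ccccc2)C(C)(C)C)CO[Si](C)(C)C(C)(C)C)O1 | intermediate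
13 | (3S,4S,5R)-3,4-dimethyl analogue of 12 | O=C1[C@@H](C)[C@H](C)[C@@H](C[C@@H](CO[Si](c2ccccc2)(c2ccccc2)C(C)(C)C)CO[Si](C)(C)C(C)(C)C)O1 | intermediate
14 | 2-bromo-N-methoxy-N-methylacetamide | CON(C)C(=O)CBr | starting material
15 | (3S,4S,5R)-lactone with quaternary C9 bearing the Weinreb acetamide arm | O=C1[C@@](C)(CC(=O)N(C)OC)[C@H](C)[C@@H](C[C@@H](CO[Si](c2ccccc2)(c2ccccc2)C(C)(C)C)CO[Si](C)(C)C(C)(C)C)O1 | intermediate
16 | 3-bromofuran | Brc1ccoc1 | starting material
17 | (3S,4S,5R)-lactone with 2-(furan-3-yl)-2-oxoethyl arm | O=C1[C@@](C)(CC(=O)c2ccoc2)[C@H](C)[C@@H](C[C@@H](CO[Si](c2ccccc2)(c2ccccc2)C(C)(C)C)CO[Si](C)(C)C(C)(C)C)O1 | intermediate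
18 | (3S,4S,5R)-lactone with C12 dioxolane | O=C1[C@@](C)(CC2(OCCO2)c2ccoc2)[C@H](C)[C@@H](C[C@@H](CO[Si](c2ccccc2)(c2ccccc2)C(C)(C)C)CO[Si](C)(C)C(C)(C)C)O1 | intermediate
19 | (5R,7R,8S,9S)-7-hydroxy C10 methyl ketone (open form of the lactol) | CC(=O)[C@@](C)(CC1(OCCO1)c1ccoc1)[C@H](C)[C@H](O)C[C@@H](CO[Si](c1ccccc1)(c1ccccc1)C(C)(C)C)CO[Si](C)(C)C(C)(C)C | intermediate
20 | dipotassium C7-alkoxide C10-enolate of 19 (not isolated) | [K+].[K+].C=C([O-])[C@@](C)(CC1(OCCO1)c1ccoc1)[C@H](C)[C@H]([O-])C[C@@H](CO[Si](c1ccccc1)(c1ccccc1)C(C)(C)C)CO[Si](C)(C)C(C)(C)C | intermediate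
21 | (5R,7R,8S,9S)-C10 TBS enol ether, key-step substrate | C=C(O[Si](C)(C)C(C)(C)C)[C@@](C)(CC1(OCCO1)c1ccoc1)[C@H](C)[C@H](O[Si](C)(C)C(C)(C)C)C[C@@H](CO[Si](c1ccccc1)(c1ccccc1)C(C)(C)C)CO[Si](C)(C)C(C)(C)C | intermediate
22 | (5R,7R,8S,9S)-furan-fused cycloheptanone, key-step product | O=C1Cc2occc2C2(OCCO2)C[C@@]1(C)[C@H](C)[C@H](O[Si](C)(C)C(C)(C)C)C[C@@H](CO[Si](c1ccccc1)(c1ccccc1)C(C)(C)C)CO[Si](C)(C)C(C)(C)C | intermediate
23 | allyl bromide | C=CCBr | starting material
24 | C1-allyl ketone (C1 epimers) | O=C1C(CC=C)c2occc2C2(OCCO2)C[C@@]1(C)[C@H](C)[C@H](O[Si](C)(C)C(C)(C)C)C[C@@H](CO[Si](c1ccccc1)(c1ccccc1)C(C)(C)C)CO[Si](C)(C)C(C)(C)C | intermediate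
25 | C4 alcohol (C1 epimers) | O=C1C(CC=C)c2occc2C2(OCCO2)C[C@@]1(C)[C@H](C)[C@H](O[Si](C)(C)C(C)(C)C)C[C@@H](CO[Si](c1ccccc1)(c1ccccc1)C(C)(C)C)CO | intermediate
26 | C4 aldehyde (C1 epimers) | O=C1C(CC=C)c2occc2C2(OCCO2)C[C@@]1(C)[C@H](C)[C@H](O[Si](C)(C)C(C)(C)C)C[C@@H](CO[Si](c1ccccc1)(c1ccccc1)C(C)(C)C)C=O | intermediate
27 | (1R,5S,7R,8S,9S,10S)-ring B aldol (5-formyl; 10-hydroxy; 1-allyl) | CC(C)(C)[Si](C)(C)O[C@@H]1C[C@@](CO[Si](c2ccccc2)(c2ccccc2)C(C)(C)C)(C=O)[C@]2(O)[C@@H](CC=C)c3occc3C3(OCCO3)C[C@@]2(C)[C@@H]1C | intermediate
28 | (1R,5S,7R,8S,9S,10S)-5-ethynyl enyne | CC(C)(C)[Si](C)(C)O[C@@H]1C[C@@](CO[Si](c2ccccc2)(c2ccccc2)C(C)(C)C)(C#C)[C@]2(O)[C@@H](CC=C)c3occc3C3(OCCO3)C[C@@]2(C)[C@@H]1C | intermediate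
29 | (1R,5S,7R,8S,9S,10S)-4-vinyl-3-ene with ring A closed | CC(C)(C)[Si](C)(C)O[C@@H]1C[C@@]2(CO[Si](c3ccccc3)(c3ccccc3)C(C)(C)C)C(C=C)=CC[C@H]3c4occc4C4(OCCO4)C[C@@](C)([C@@H]1C)[C@]23O | intermediate
30 | (1R,5S,7R,8S,9S,10S)-C18 enal | CC(C)(C)[Si](C)(C)O[C@@H]1C[C@@]2(CO[Si](c3ccccc3)(c3ccccc3)C(C)(C)C)C(C=O)=CC[C@H]3c4occc4C4(OCCO4)C[C@@](C)([C@@H]1C)[C@]23O | intermediate
31 | (1R,5S,7R,8S,9S,10S)-C18 carboxylic acid | CC(C)(C)[Si](C)(C)O[C@@H]1C[C@@]2(CO[Si](c3ccccc3)(c3ccccc3)C(C)(C)C)C(C(=O)O)=CC[C@H]3c4occc4C4(OCCO4)C[C@@](C)([C@@H]1C)[C@]23O | intermediate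
32 | desilylated 7,10,19-trihydroxy C18 acid with C12 dioxolane (not isolated) | O[C@@H]1C[C@@]2(CO)C(C(=O)O)=CC[C@H]3c4occc4C4(OCCO4)C[C@@](C)([C@@H]1C)[C@]23O | intermediate
33 | 7-deacetyl target (1R,5S,7R,8S,9S,10S) | O[C@@H]1C[C@@]23COC(=O)C2=CC[C@H]2c4occc4C(=O)C[C@@](C)([C@@H]1C)[C@@]23O | intermediate
34 | CNP0329797.2 (1R,5S,7R,8S,9S,10S) | CC(=O)O[C@@H]1C[C@@]23COC(=O)C2=CC[C@H]2c4occc4C(=O)C[C@@](C)([C@@H]1C)[C@@]23O | target

**Step count and risk**

Total step count: 26. Longest linear sequence: 26 steps (1 → 34); 2, 9, 14, 16 and 23 are purchased and enter directly.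

Step 16 (key step). The most likely failures are over-oxidation of the furan (substrate or the more electron-rich product), capture of the radical cation by methanol before ring closure, and hydrolytic loss of the enol silyl group in the acidic anode layer. All three are consequences of the small gap in oxidation potential between enol ether and furan and of the slower seven-membered closure. The fallback sets out from 19 and returns at 22. Bromination of the furan at C16 (N-bromosuccinimide, DMF, −20 °C) gives the 2-bromofuran-3-yl hydroxy ketone F1. Silylation of O7 (TBSOTf, 2,6-lutidine, −78 °C) gives the bromo methyl ketone silyl ether F2. Palladium-catalysed intramolecular α-arylation of the methyl ketone (Pd2(dba)3, Xantphos, NaOt-Bu, toluene, 80 °C) then forms the C1–C16 bond by a two-electron pathway and delivers 22.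

Step 20. The most likely failure is poor facial selectivity under partly thermodynamic control. A ring B chair with C20 equatorial avoids the three syn-axial groups of the desired product and would lead to the cis-fused C5/C10 diastereomer. Elimination of silanolate from C19 in the aldehyde enolate and an unfavourable aldol equilibrium at the hindered ketone are further risks. The fallback sets out from 26 and returns at 27. Soft enolisation of the aldehyde only (Et3SiOTf, Et3N, CH2Cl2, −78 °C) gives the C4 enol triethylsilyl ether F3. BF3·OEt2 at −78 °C then closes ring B by an irreversible intramolecular Mukaiyama aldol addition under kinetic control. C1 does not equilibrate in this variant, so a C1-epimeric by-product would have to be separated.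

Step 15. The most likely failure is silylation of the cyclic lactolate oxygen before the ring opens, giving a silyl ketal instead of the enol ether, because ring opening and enolisation of the hindered methyl ketone may be slower than O-silylation. The fallback sets out from 18 and returns at 21. Aminolysis of the lactone (MeNH(OMe)·HCl, i-PrMgCl, THF, −20 → 0 °C) gives the γ-hydroxy Weinreb amide F4, and silylation (TBSOTf, 2,6-lutidine) gives its C7 silyl ether F5. MeMgBr gives the C7-silyloxy methyl ketone F6, and LiN(SiMe3)2/TBSCl converts F6 to 21, so that no lactol is ever formed.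

Step 12. The most likely failure is loss of chemoselectivity: 3-furyllithium may add to the lactone carbonyl or deprotonate C11 of the amide, since both carbonyl groups are electrophilic toward an aryllithium. The fallback sets out from 13 and returns at 17. Alkylation of the enolate of 13 with allyl bromoacetate gives the allyl ester F7, and deallylation (Pd(PPh3)4, morpholine) gives the C12 acid F8. Oxalyl chloride gives the acid chloride F9, and Stille acylation with tributyl(3-furyl)stannane (Pd(PPh3)4, THF, 50 °C) gives 17 without any organolithium.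

Step 23. The most likely failure is osmylation of the ring alkene or of the electron-rich 2,3-dialkylfuran in competition with the vinyl group, since all three are nucleophilic π-systems. The fallback sets out from 28 and returns at 33, bypassing every oxidant. Markovnikov hydroiodination of the alkyne (B-iodo-9-borabicyclo[3.3.1]nonane, then AcOH) gives the 2-iodoalkene F10. Methoxycarbonylation (Pd(OAc)2, PPh3, CO, MeOH, Et3N) gives the α-substituted acrylate F11, and ring-closing metathesis with the allyl group (second-generation Grubbs catalyst) gives the ring A methyl ester F12. The conditions of step 25 then desilylate, deketalise and lactonise F12 by transesterification to 33.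

## Further compounds

F1 | step 16 | 2-bromofuran-3-yl hydroxy methyl ketone (C16 bromide of 19) | CC(=O)[C@@](C)(CC1(OCCO1)c1ccoc1Br)[C@H](C)[C@H](O)C[C@@H](CO[Si](c1ccccc1)(c1ccccc1)C(C)(C)C)CO[Si](C)(C)C(C)(C)C
F2 | step 16 | C7 TBS ether of F1 | CC(=O)[C@@](C)(CC1(OCCO1)c1ccoc1Br)[C@H](C)[C@H](O[Si](C)(C)C(C)(C)C)C[C@@H](CO[Si](c1ccccc1)(c1ccccc1)C(C)(C)C)CO[Si](C)(C)C(C)(C)C
F3 | step 20 | C4 enol triethylsilyl ether of 26 | O=C1C(CC=C)c2occc2C2(OCCO2)C[C@@]1(C)[C@H](C)[C@H](O[Si](C)(C)C(C)(C)C)CC(CO[Si](c1ccccc1)(c1ccccc1)C(C)(C)C)=CO[Si](CC)(CC)CC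
F4 | step 15 | γ-hydroxy Weinreb amide from 18 | CON(C)C(=O)[C@@](C)(CC1(OCCO1)c1ccoc1)[C@H](C)[C@H](O)C[C@@H](CO[Si](c1ccccc1)(c1ccccc1)C(C)(C)C)CO[Si](C)(C)C(C)(C)C
F5 | step 15 | C7 TBS ether of F4 | CON(C)C(=O)[C@@](C)(CC1(OCCO1)c1ccoc1)[C@H](C)[C@H](O[Si](C)(C)C(C)(C)C)C[C@@H](CO[Si](c1ccccc1)(c1ccccc1)C(C)(C)C)CO[Si](C)(C)C(C)(C)C
F6 | step 15 | C7-silyloxy C10 methyl ketone | CC(=O)[C@@](C)(CC1(OCCO1)c1ccoc1)[C@H](C)[C@H](O[Si](C)(C)C(C)(C)C)C[C@@H](CO[Si](c1ccccc1)(c1ccccc1)C(C)(C)C)CO[Si](C)(C)C(C)(C)C
F7 | step 12 | allyl ester lactone (C12 as allyl carboxylate) | O=C1[C@@](C)(CC(=O)OCC=C)[C@H](C)[C@@H](C[C@@H](CO[Si](c2ccccc2)(c2ccccc2)C(C)(C)C)CO[Si](C)(C)C(C)(C)C)O1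
F8 | step 12 | C12 carboxylic acid lactone | O=C1[C@@](C)(CC(=O)O)[C@H](C)[C@@H](C[C@@H](CO[Si](c2ccccc2)(c2ccccc2)C(C)(C)C)CO[Si](C)(C)C(C)(C)C)O1
F9 | step 12 | C12 acid chloride lactone | O=C1[C@@](C)(CC(=O)Cl)[C@H](C)[C@@H](C[C@@H](CO[Si](c2ccccc2)(c2ccccc2)C(C)(C)C)CO[Si](C)(C)C(C)(C)C)O1
F10 | step 23 | 2-iodoalkene from 28 (C4 iodide) | CC(C)(C)[Si](C)(C)O[C@@H]1C[C@@](CO[Si](c2ccccc2)(c2ccccc2)C(C)(C)C)(C(I)=C)[C@]2(O)[C@@H](CC=C)c3occc3C3(OCCO3)C[C@@]2(C)[C@@H]1C
F11 | step 23 | α-substituted methyl acrylate (C18 ester on C4) | CC(C)(C)[Si](C)(C)O[C@@H]1C[C@@](CO[Si](c2ccccc2)(c2ccccc2)C(C)(C)C)(C(=C)C(=O)OC)[C@]2(O)[C@@H](CC=C)c3occc3C3(OCCO3)C[C@@]2(C)[C@@H]1C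
F12 | step 23 | ring A methyl ester (methyl ester of 31) | CC(C)(C)[Si](C)(C)O[C@@H]1C[C@@]2(CO[Si](c3ccccc3)(c3ccccc3)C(C)(C)C)C(C(=O)OC)=CC[C@H]3c4occc4C4(OCCO4)C[C@@](C)([C@@H]1C)[C@]23O
A1 | alternative 1 | (E)-ethylidene lactone on quaternary C5 with C6=C7 silyl enol ether | C/C=C1/C(=O)OC[C@]12C=C(O[Si](C)(C)C(C)(C)C)[C@@H](C)[C@]3(C)CC(=O)c4ccoc4C[C@@]23O
A2 | alternative 1 | (Z)-2-iodobut-2-enoate of the C19 alcohol on the ring B cyclohexene | C/C=C(\I)C(=O)OCC1=C[C@@H](O[Si](C)(C)C(C)(C)C)[C@@H](C)[C@]2(C)CC(=O)c3ccoc3C[C@@]12O
A3 | alternative 2 | 7-oxanorbornene cycloadduct (oxygen bridge C10 to C3) | O=C1OC[C@@]23C[C@@H](O[Si](C)(C)C(C)(C)C)[C@@H](C)[C@](C)(CCO[Si](C)(C)C(C)(C)C)[C@@]2(O4)C=C[C@H]4[C@@H]13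
A4 | alternative 2 | 2-alkylfuran tethered to the 4-substituted butenolide | O=C1OCC(C[C@@H](O[Si](C)(C)C(C)(C)C)[C@@H](C)[C@](C)(CCO[Si](C)(C)C(C)(C)C)c2ccco2)=C1
A5 | alternative 3 | ring A/ring B ketol with C2 ketone; C3=C4 ester; 3-bromofuryl on C1 | COC(=O)C1=CC(=O)[C@@H](c2occc2Br)[C@]2(O)[C@@](C)(CC(OC)OC)[C@H](C)[C@H](O[Si](C)(C)C(C)(C)C)C[C@@]12CO[Si](C)(C)C(C)(C)C
A6 | alternative 3 | ring B cyclohexanone (C10 ketone; C5 epimers) | O=C1C(CO[Si](C)(C)C(C)(C)C)C[C@@H](O[Si](C)(C)C(C)(C)C)[C@@H](C)[C@]1(C)CC(OC)OC
A7 | alternative 3 | ynone ester (methyl 5-(3-bromofuran-2-yl)-4-oxopent-2-ynoate) | COC(=O)C#CC(=O)Cc1occc1Br
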